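**Plan**

- Retrosynthesis: the C3–C4 single bonds of both chromans and the Cα–Cβ bond of the propanone go back to C=C, and the ketone-flanking 2'-OH is re-closed onto Cβ as the C2–O1 bond of a flavanone. The whole C6–C3–C6 core with its four oxygens is then naringenin. In each 2H-pyran the aryl–C4 bond is re-drawn as aryl–C3, giving a 3-(hydroxymethyl)-2,2-dimethyl-2,3-dihydrofuran, whose O–CMe2, aryl–CH and O–CH2 bonds lead back to the phenol and a C5 allylic chloride.
- Forward: double O-allylation of naringenin, double aromatic Claisen shift, double closure to the two five-membered cyclic ethers, then one step that enlarges both five-membered rings to the six-membered pyran rings, and last an alkaline hydrogenation that saturates both chromenes and opens the pyranone.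
- Enabling feature: in each dihydrofuran the CH2–O carbon hangs on the ring CH next to an oxygenated arene carbon (A ring: the carbon between O7 and O1 and para to 5-OH; B ring: the carbon ortho to O4'). Ionisation at CH2 is therefore aryl-bridged, and the aryl carbon moves from CH to CH2.
- Regiochemistry: the pyranone of the flavanone is a temporary ring that ties up one ortho oxygen, and its C4=O chelates the other (5-OH). Only O7, para to the carbonyl, is alkylated and cyclised; the two A-ring ortho carbons become equivalent once the pyranone is opened.
- Stereochemistry: the target has no stereocentre. The flavanone C2 and the two benzylic CH centres of the intermediates are racemic or mixed and are all erased in steps 4 and 5.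

Key step: step 4

Remark: the target is achiral (each chroman C2 carries two methyl groups), so no enantiomer has to be chosen.
Remark: racemic naringenin and (E)-4-chloro-3-methylbut-2-en-1-yl acetate (the C5 chloro-acetate of industrial vitamin A chemistry) are taken as purchasable; the alkene geometry of the latter is lost in step 2.
Remark: in step 2 the A-ring allyl group can move to C8 or C6 of the flavanone. C8 is drawn; a C6 isomer would give the same target after step 5 and can be carried along.

**Step 1**
Reactants: 1 (±)-naringenin; 2 (E)-4-chloro-3-methylbut-2-en-1-yl acetate (2.2 equiv)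
Product: 3 (±)-7,4'-bis-O-[(E)-4-acetoxy-2-methylbut-2-en-1-yl]naringenin
Conditions: K2CO3 (2.5 equiv), KI (0.2 equiv), acetone, reflux
Reagents that add atoms: none
Why: Williamson etherification in which carbonate ionises only the two non-chelated phenols (7-OH and 4'-OH), the 5-OH being hydrogen-bonded to C4=O and the second ortho oxygen being held as the pyranone O1, so the primary allylic chloride (iodide in situ) should be taken up by SN2 at O7 and O4' as in the usual 7,4'-di-O-alkylation of 5,7,4'-trihydroxyflavanones; no stereocentre is formed.

**Step 2**
Reactants: 3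
Product: 4 8-(1-acetoxy-3-methylbut-3-en-2-yl)-2-[3-(1-acetoxy-3-methylbut-3-en-2-yl)-4-hydroxyphenyl]-5,7-dihydroxychroman-4-one (diastereomer mixture)
Conditions: PhNEt2, 195 °C, Ar, sealed tube
Reagents that add atoms: none
Why: Aromatic Claisen rearrangement ([3,3]-sigmatropic shift through a chair transition state) of each aryl allyl ether should deliver the allyl terminus CH(CH2OAc) to the free ortho carbon (C8 on the A ring, C3' on the B ring) and regenerate the phenol next to a new isopropenyl group; the two benzylic stereocentres form without control, which is harmless because step 4 erases them.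

**Step 3**
Reactants: 4
Product: 6 5-hydroxy-9-(hydroxymethyl)-2-[3-(hydroxymethyl)-2,2-dimethyl-2,3-dihydro-1-benzofuran-5-yl]-8,8-dimethyl-2,3,8,9-tetrahydro-4H-furo[2,3-h]chromen-4-one (diastereomer mixture), via bis-dihydrofuran diacetate 5 (not isolated)
Conditions: Amberlyst-15, PhMe, 80 °C; then MeOH, 60 °C
Reagents that add atoms: none
Why: Acid-catalysed Markovnikov hydroalkoxylation (the classical o-(2-methylallyl)phenol to 2,2-dimethyl-2,3-dihydrobenzofuran cyclisation, 5-exo-trig onto the tertiary cation) should close both five-membered rings, O7 being the only free hydroxyl next to the A-ring side chain, and the same sulfonic acid resin then transesterifies the two primary acetates with methanol; no stereocentre is set because the new C–O carbon carries two methyl groups.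

**Step 4**
Reactants: 6
Product: 8 5-hydroxy-8,8-dimethyl-2-(2,2-dimethyl-2H-chromen-6-yl)-2,3-dihydro-4H,8H-pyrano[2,3-h]chromen-4-one (racemic), via bis-triflate 7 (not isolated)
Conditions: Tf2O (2.3 equiv), 2,6-di-tert-butyl-4-methylpyridine (5 equiv), CH2Cl2, −78 → 40 °C
Reagents that add atoms: none
Why: With Tf2O and the hindered base each primary alcohol becomes a neopentyl-type triflate (7) that cannot be displaced from the rear, so on warming it ionises only with help from the neighbouring arene: the aromatic carbon bearing the dihydrofuran CH (C9a of the furochromenone, flanked by O7 and O1 and para to 5-OH; C3a of the benzofuran, ortho to its ring oxygen) attacks the CH2 carbon to give a spiro-cyclopropane arenium (phenonium) ion. Cleavage of the old C(aryl)–CH bond of this ion completes a Wagner–Meerwein 1,2-aryl shift, so each 2,2-dimethyl-2,3-dihydrofuran grows into a six-membered 2,2-dimethylpyran, and loss of a proton (directly or after a 1,2-hydride shift to the benzylic cation) should give the conjugated 2H-chromene. The closest known reaction type is the solvolytic Demjanov/Wagner–Meerwein ring expansion of benzo-fused cycloalkylmethyl sulfonates and of 3-(halomethyl)indolines or 2,3-dihydrobenzofurans through aryl-bridged cations. Both pyran rings are closed by ring enlargement (the exocyclic carbon is inserted between C-aryl and C3 by a 3-exo-tet ipso attack and reopening), not by a new cyclisation onto oxygen, so the O7–aryl and O4'–aryl bonds chosen in step 3 are carried over unchanged. No stereocentre is created, and the two benzylic stereocentres of 6 become sp2 carbons, which removes the diastereomer mixture. The step needs rearrangement to win over direct substitution, E2 elimination to an exocyclic alkene, methyl migration and oxygen bridging (ring contraction) in the cation; the hindered primary centre, the non-nucleophilic triflate and pyridine, and above all the oxygen atoms ortho and para to each migrating carbon, which make aryl bridging the fastest ionisation path, are what should secure this.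

**Step 5**
Reactants: 8
Product: 9 1-(5,7-dihydroxy-2,2-dimethylchroman-6-yl)-3-(2,2-dimethylchroman-6-yl)propan-1-one (target)
Conditions: H2 (1 atm), 10% Pd/C, 2 M aq. KOH/EtOH, 25 °C; then aq. HCl to pH 3
Reagents that add atoms: none
Why: Alkaline catalytic hydrogenation of the kind used to turn flavanones into dihydrochalcones: hydroxide opens the 5-hydroxyflavanone by E1cB (retro-oxa-Michael) to the chalcone phenolate, whose C=C should be hydrogenated irreversibly on Pd together with the two styrene-type chromene C=C bonds while the doubly ortho-oxygenated aryl ketone is left alone; the last stereocentre (flavanone C2) becomes CH2, so the product is achiral.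

**Compound list**

1 | (±)-naringenin, 5,7-dihydroxy-2-(4-hydroxyphenyl)chroman-4-one | O=C1CC(c2ccc(O)cc2)Oc2cc(O)cc(O)c12 | starting material
2 | (E)-4-chloro-3-methylbut-2-en-1-yl acetate | CC(=O)OC/C=C(\C)CCl | starting material
3 | (±)-7,4'-bis-O-[(E)-4-acetoxy-2-methylbut-2-en-1-yl]naringenin | CC(=O)OC/C=C(\C)COc1ccc(cc1)C1CC(=O)c2c(O)cc(OC/C(C)=C/COC(C)=O)cc2O1 | intermediate
4 | 8-(1-acetoxy-3-methylbut-3-en-2-yl)-2-[3-(1-acetoxy-3-methylbut-3-en-2-yl)-4-hydroxyphenyl]-5,7-dihydroxychroman-4-one (diastereomer mixture) | CC(=O)OCC(C(C)=C)c1cc(ccc1O)C1CC(=O)c2c(O)cc(O)c(C(COC(C)=O)C(C)=C)c2O1 | intermediate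
5 | {5-[9-(acetoxymethyl)-5-hydroxy-8,8-dimethyl-4-oxo-2,3,8,9-tetrahydro-4H-furo[2,3-h]chromen-2-yl]-2,2-dimethyl-2,3-dihydro-1-benzofuran-3-yl}methyl acetate (diastereomer mixture) | CC(=O)OCC1c2cc(ccc2OC1(C)C)C1CC(=O)c2c(O)cc3OC(C)(C)C(COC(C)=O)c3c2O1 | intermediate (not isolated)
6 | 5-hydroxy-9-(hydroxymethyl)-2-[3-(hydroxymethyl)-2,2-dimethyl-2,3-dihydro-1-benzofuran-5-yl]-8,8-dimethyl-2,3,8,9-tetrahydro-4H-furo[2,3-h]chromen-4-one (diastereomer mixture) | OCC1c2cc(ccc2OC1(C)C)C1CC(=O)c2c(O)cc3OC(C)(C)C(CO)c3c2O1 | intermediate
7 | bis(trifluoromethanesulfonate) of 6 | FC(F)(F)S(=O)(=O)OCC1c2cc(ccc2OC1(C)C)C1CC(=O)c2c(O)cc3OC(C)(C)C(COS(=O)(=O)C(F)(F)F)c3c2O1 | intermediate (not isolated)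
8 | 5-hydroxy-8,8-dimethyl-2-(2,2-dimethyl-2H-chromen-6-yl)-2,3-dihydro-4H,8H-pyrano[2,3-h]chromen-4-one (racemic) | CC1(C)C=Cc2cc(ccc2O1)C1CC(=O)c2c(O)cc3OC(C)(C)C=Cc3c2O1 | intermediate
9 | 1-(5,7-dihydroxy-2,2-dimethylchroman-6-yl)-3-(2,2-dimethylchroman-6-yl)propan-1-one (CNP0080574.0, achiral) | CC1(C)CCc2cc(CCC(=O)c3c(O)cc4c(c3O)CCC(C)(C)O4)ccc2O1 | target

**Step count and risks**

Total steps: 5. Longest linear sequence: 5 (fully linear from naringenin).

Steps most likely to fail:

1. Step 4. The cationic manifold may leak: the bridged ion may return without enlargement, a methyl group may migrate from CMe2 to give an oxocarbenium ion, or the ring oxygen may bridge and contract the new pyran to an isopropenyl-dihydrofuran; bridging on the less activated B ring may also be slow. Fallback: setting out from 6, the two primary alcohols are converted under Appel conditions (PPh3, I2, imidazole) into the bis(iodomethyl) compound F1. F1 is then treated with (Me3Si)3SiH and AIBN in toluene at 110 °C, the silane being added by syringe pump so that the primary radicals live long enough for the neophyl 1,2-aryl shift (radical instead of cationic ring expansion). This should give the bis-chroman flavanone F2 directly at the saturated oxidation level. F2 is opened under the conditions of step 5 and the route is rejoined at 9.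

2. Step 2. At 195 °C the free ortho-allylphenols may be eroded by abnormal Claisen rearrangement through a spirodienone, acetyl scrambling between the side-chain acetate and the phenol, or premature and unselective ring closure; the B-ring shift may also remain incomplete. Fallback: setting out from 3, the rearrangement is run as an acetylative Claisen reaction (Ac2O, NaOAc, PhNEt2, 190 °C), so that every phenol is trapped as its acetate as soon as it forms; this gives the penta-acetate F3. Acid methanolysis (HCl, MeOH, 50 °C) frees the triphenol diol F4, which closes on Amberlyst-15 in toluene as in step 3, and the route is rejoined at 6.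

3. Step 3. The protonated isopropenyl group may lose a proton towards the benzylic carbon (alkene migration into conjugation with the arene) or alkylate a second molecule instead of being captured by the phenol. Fallback: setting out from 4, ring closure is induced by an electrophile instead of a proton: N-(phenylseleno)phthalimide with catalytic camphorsulfonic acid in CH2Cl2 at −78 to 0 °C should give the bis(phenylselanylmethyl) dihydrofuran F5 by 5-exo selenoetherification with oxygen on the tertiary carbon. Bu3SnH and AIBN in toluene at 80 °C then replace selenium by hydrogen, and the route is rejoined at 5, which is methanolysed as in step 3.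

**Further compounds**

F1 | step 4 | 5-hydroxy-9-(iodomethyl)-2-[3-(iodomethyl)-2,2-dimethyl-2,3-dihydro-1-benzofuran-5-yl]-8,8-dimethyl-2,3,8,9-tetrahydro-4H-furo[2,3-h]chromen-4-one | ICC1c2cc(ccc2OC1(C)C)C1CC(=O)c2c(O)cc3OC(C)(C)C(CI)c3c2O1
F2 | step 4 | 5-hydroxy-8,8-dimethyl-2-(2,2-dimethylchroman-6-yl)-2,3,9,10-tetrahydro-4H,8H-pyrano[2,3-h]chromen-4-one | CC1(C)CCc2cc(ccc2O1)C1CC(=O)c2c(O)cc3OC(C)(C)CCc3c2O1
F3 | step 2 | 5,7-diacetoxy-8-(1-acetoxy-3-methylbut-3-en-2-yl)-2-[4-acetoxy-3-(1-acetoxy-3-methylbut-3-en-2-yl)phenyl]chroman-4-one | CC(=O)OCC(C(C)=C)c1cc(ccc1OC(C)=O)C1CC(=O)c2c(OC(C)=O)cc(OC(C)=O)c(C(COC(C)=O)C(C)=C)c2O1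
F4 | step 2 | 5,7-dihydroxy-8-(1-hydroxy-3-methylbut-3-en-2-yl)-2-[4-hydroxy-3-(1-hydroxy-3-methylbut-3-en-2-yl)phenyl]chroman-4-one | OCC(C(C)=C)c1cc(ccc1O)C1CC(=O)c2c(O)cc(O)c(C(CO)C(C)=C)c2O1
F5 | step 3 | {5-[9-(acetoxymethyl)-5-hydroxy-8-methyl-4-oxo-8-(phenylselanylmethyl)-2,3,8,9-tetrahydro-4H-furo[2,3-h]chromen-2-yl]-2-methyl-2-(phenylselanylmethyl)-2,3-dihydro-1-benzofuran-3-yl}methyl acetate | CC(=O)OCC1c2cc(ccc2OC1(C)C[Se]c1ccccc1)C1CC(=O)c2c(O)cc3OC(C)(C[Se]c4ccccc4)C(COC(C)=O)c3c2O1
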